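**Retrosynthetic overview**

1. The strategy rests on the trans-2-aryl-3-(hydroxymethyl)-2,3-dihydrobenzofuran core. C3 carries arene carbon C3a and a one-carbon exocyclic CH2OH beside the O1–C2(aryl) stereocentre, which is what a 2-arylchroman-4-one gives when C4a shifts from C4 to C3 and C4 leaves the ring as a carboxylate.
2. Target 14 ⇐ diester 13 (reduction of both esters) ⇐ aryl bromide 11 + methyl acrylate 12 (Mizoroki–Heck).
3. 11 ⇐ (S)-flavanone 7 (oxidative six-to-five ring contraction: C3–C4a formed, C4–C4a broken) ⇐ chromone 5 + boronic acid 6 (enantioselective conjugate arylation).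
4. 5 ⇐ enaminone 4 ⇐ bromo ketone 2 + amide acetal 3; 2 ⇐ acetophenone 1 (bromination).
5. Ring order: both arenes are bought; the pyranone ring is closed first, ring B is joined at C2, the pyranone is contracted to the dihydrofuran, and the propenyl chain is attached last.

Key step: step 5

Assumption: the (R)-antipode of the pyridine–oxazoline ligand is taken, by analogy with the facial preference of this catalyst type on cyclic enones, to deliver the 2S flavanone; if the sense proves opposite, the (S)-ligand is used and nothing else changes.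

**Route**

Step 1
Reactants: 1 2'-hydroxy-3'-methoxyacetophenone
Product: 2 5'-bromo-2'-hydroxy-3'-methoxyacetophenone
Conditions: NBS (1.05 equiv), MeCN, 0 °C to rt
Reagents that add atoms: N-bromosuccinimide O=C1CCC(=O)N1Br
Why: Electrophilic aromatic bromination in which the phenol, the strongest donor, directs to its only free ortho/para position (C5', para to OH), while NBS in acetonitrile avoids acid-catalysed bromination of the acetyl group.

Step 2
Reactants: 2 5'-bromo-2'-hydroxy-3'-methoxyacetophenone; 3 N,N-dimethylformamide dimethyl acetal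
Product: 4 (E)-1-(5-bromo-2-hydroxy-3-methoxyphenyl)-3-(dimethylamino)prop-2-en-1-one
Conditions: 3 (1.5 equiv), toluene, 100 °C
Reagents that add atoms: N,N-dimethylformamide dimethyl acetal (3) COC(OC)N(C)C
Why: Enaminone condensation of the methyl ketone with the amide acetal, driven by loss of two molecules of methanol, should give the E vinylogous amide and install the carbon that becomes C2 of the chromone.

Step 3
Reactants: 4 (E)-1-(5-bromo-2-hydroxy-3-methoxyphenyl)-3-(dimethylamino)prop-2-en-1-one
Product: 5 6-bromo-8-methoxychromone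
Conditions: conc. aq. HCl, CH2Cl2, 40 °C
Reagents that add atoms: none
Why: Acid-promoted intramolecular oxa-Michael addition of the phenol to the protonated enaminone (6-endo) followed by elimination of dimethylamine (addition–elimination) should close the aromatic pyranone ring.

Step 4
Reactants: 5 6-bromo-8-methoxychromone; 6 3,4-dimethoxyphenylboronic acid
Product: 7 (S)-6-bromo-2-(3,4-dimethoxyphenyl)-8-methoxychroman-4-one
Conditions: 6 (2 equiv), Pd(OCOCF3)2 (5 mol%), (R)-t-BuPyOx [(R)-4-tert-butyl-2-(pyridin-2-yl)-4,5-dihydrooxazole, 6 mol%], NH4PF6 (30 mol%), H2O (5 equiv), ClCH2CH2Cl, 60 °C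
Reagents that add atoms: 3,4-dimethoxyphenylboronic acid (6) COc1ccc(B(O)O)cc1OC
Why: Enantioselective conjugate arylation (Hayashi–Miyaura-type 1,4-addition) in which 6 transmetalates to the cationic divalent palladium–pyridine-oxazoline complex, the chromone C2=C3 bond inserts face-selectively into the aryl–palladium bond within the chiral pocket (this sets C2 as S), and water protonates the palladium enolate without zerovalent palladium ever forming, so the aryl bromide stays intact.

Step 5
Reactants: 7 (S)-6-bromo-2-(3,4-dimethoxyphenyl)-8-methoxychroman-4-one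
Product: 11 methyl (2S,3S)-5-bromo-2-(3,4-dimethoxyphenyl)-7-methoxy-2,3-dihydrobenzofuran-3-carboxylate, via enol ether 8 (not isolated), via iodane ketal 9 (not isolated), via trimethyl orthoester 10 (not isolated)
Conditions: PhI(OAc)2 (1.2 equiv), conc. H2SO4 (cat.), HC(OMe)3/MeOH, 0 °C to rt, short reaction time; then H2O; then aq. NaHCO3
Reagents that add atoms: trimethyl orthoformate COC(OC)OC and methanol CO (the ester methoxy group); water O (the ester carbonyl oxygen, delivered when the orthoester is hydrolysed in the quench)
Why: Acid and orthoformate turn the C4 ketone into enol ether 8, whose C3 attacks the electrophilic trivalent iodine on the face opposite the equatorial C2 aryl group while methanol caps C4, giving the 2,3-trans iodane ketal 9; its equatorial C3–I bond is antiperiplanar to the C4–C4a ring bond, so arene carbon C4a, pushed by the two ketal oxygens on C4 and assisted by the ortho ring oxygen O1, shifts from C4 to C3 with expulsion of iodobenzene, and the dimethoxycarbenium ion left at the old C4 is caught by methanol as orthoester 10 and hydrolysed to the methyl ester in the quench. The closest known reaction type is the oxidative ring contraction of flavanones to methyl trans-2-aryl-2,3-dihydrobenzofuran-3-carboxylates with trivalent iodine or trivalent thallium oxidants in trimethyl orthoformate. The dihydrofuran ring (O1–C2–C3–C3a–C7a) is closed not by a cyclisation but by a 1,2-aryl shift through a bridged phenonium-like transition state, a six-to-five contraction in which C3–C4a forms as C4–C4a breaks. C2 is not touched, and the new C3 stereocentre is set by substrate control: anti iodination followed by inversion at C3 places the ester trans to the aryl group (2S,3S), which is also the more stable diastereomer. The step needs C4a to migrate in preference to the electron-rich ring B aryl group (which would lead into the isoflavone manifold) and needs the benzylic C2–O1 bond not to ionise; the equatorial aryl group, which is gauche rather than antiperiplanar to the C3–I bond in the diequatorial conformer, should secure the first, and low temperature with brief exposure to a small amount of acid the second.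

Step 6
Reactants: 11 methyl (2S,3S)-5-bromo-2-(3,4-dimethoxyphenyl)-7-methoxy-2,3-dihydrobenzofuran-3-carboxylate; 12 methyl acrylate
Product: 13 methyl (2S,3S)-2-(3,4-dimethoxyphenyl)-7-methoxy-5-[(E)-3-methoxy-3-oxoprop-1-enyl]-2,3-dihydrobenzofuran-3-carboxylate
Conditions: 12 (3 equiv), Pd(OAc)2 (5 mol%), P(o-tol)3 (10 mol%), NaOAc (2 equiv), DMF, 90 °C
Reagents that add atoms: methyl acrylate (12) C=CC(=O)OC
Why: Mizoroki–Heck coupling in which oxidative addition of zerovalent palladium into the C5–Br bond, syn carbopalladation of the acrylate and syn β-hydride elimination give the E enoate, while the weak acetate base should not enolise the C3 ester, so the trans relationship and C2 are preserved.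

Step 7
Reactants: 13 methyl (2S,3S)-2-(3,4-dimethoxyphenyl)-7-methoxy-5-[(E)-3-methoxy-3-oxoprop-1-enyl]-2,3-dihydrobenzofuran-3-carboxylate
Product: 14 Hierochin B, (E)-3-[(2S,3R)-2-(3,4-dimethoxyphenyl)-3-(hydroxymethyl)-7-methoxy-2,3-dihydrobenzofuran-5-yl]prop-2-en-1-ol
Conditions: i-Bu2AlH (5 equiv), CH2Cl2, −78 to 0 °C; aq. KNaC4H4O6 (potassium sodium tartrate) work-up
Reagents that add atoms: none
Why: Hydride reduction of both esters with excess i-Bu2AlH should reduce the enoate 1,2 to the E allylic alcohol without touching the alkene and the C3 ester to the primary alcohol, the low temperature keeping the transient α-aryl aldehyde (held as its aluminium hemiacetal) from epimerising, so C2 and C3 are carried over unchanged (C3 becomes R by priority change only).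

**Compound list**

1 | 2'-hydroxy-3'-methoxyacetophenone | CC(=O)c1cccc(OC)c1O | starting material
2 | 5'-bromo-2'-hydroxy-3'-methoxyacetophenone | CC(=O)c1cc(Br)cc(OC)c1O | intermediate
3 | N,N-dimethylformamide dimethyl acetal | COC(OC)N(C)C | starting material
4 | (E)-1-(5-bromo-2-hydroxy-3-methoxyphenyl)-3-(dimethylamino)prop-2-en-1-one | CN(C)/C=C/C(=O)c1cc(Br)cc(OC)c1O | intermediate
5 | 6-bromo-8-methoxychromone | O=c1ccoc2c(OC)cc(Br)cc12 | intermediate
6 | 3,4-dimethoxyphenylboronic acid | COc1ccc(B(O)O)cc1OC | starting material
7 | (S)-6-bromo-2-(3,4-dimethoxyphenyl)-8-methoxychroman-4-one | COc1ccc([C@H]2Oc3c(OC)cc(Br)cc3C(=O)C2)cc1OC | intermediate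
8 | (S)-6-bromo-2-(3,4-dimethoxyphenyl)-4,8-dimethoxy-2H-chromene (enol ether) | COc1ccc([C@H]2Oc3c(OC)cc(Br)cc3C(OC)=C2)cc1OC | intermediate
9 | (2R,3R)-3-[acetoxy(phenyl)-λ3-iodanyl]-6-bromo-2-(3,4-dimethoxyphenyl)-4,4,8-trimethoxychromane (2,3-trans; same spatial arrangement at C2 as in 7) | COc1ccc([C@H]2Oc3c(OC)cc(Br)cc3C(OC)(OC)[C@@H]2I(OC(C)=O)c2ccccc2)cc1OC | intermediate
10 | (2S,3S)-5-bromo-2-(3,4-dimethoxyphenyl)-7-methoxy-3-(trimethoxymethyl)-2,3-dihydrobenzofuran | COc1ccc([C@H]2Oc3c(OC)cc(Br)cc3[C@@H]2C(OC)(OC)OC)cc1OC | intermediate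
11 | methyl (2S,3S)-5-bromo-2-(3,4-dimethoxyphenyl)-7-methoxy-2,3-dihydrobenzofuran-3-carboxylate (trans) | COc1ccc([C@H]2Oc3c(OC)cc(Br)cc3[C@@H]2C(=O)OC)cc1OC | intermediate
12 | methyl acrylate | C=CC(=O)OC | starting material
13 | methyl (2S,3S)-2-(3,4-dimethoxyphenyl)-7-methoxy-5-[(E)-3-methoxy-3-oxoprop-1-enyl]-2,3-dihydrobenzofuran-3-carboxylate | COc1ccc([C@H]2Oc3c(OC)cc(/C=C/C(=O)OC)cc3[C@@H]2C(=O)OC)cc1OC | intermediate
14 | Hierochin B, (E)-3-[(2S,3R)-2-(3,4-dimethoxyphenyl)-3-(hydroxymethyl)-7-methoxy-2,3-dihydrobenzofuran-5-yl]prop-2-en-1-ol | COc1ccc([C@H]2Oc3c(OC)cc(/C=C/CO)cc3[C@@H]2CO)cc1OC | target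

**Step count**

Total steps: 7. Longest linear sequence: 7 steps (from 1).

**Steps most likely to fail**

Step 5 (ring contraction). The ring B aryl group is a better migrating group than the bromo-substituted ring A carbon and may shift from C2 to C3 through the minor diaxial conformer. The veratryl ring may also be oxidised by the iodane, or acid may ionise the C2–O1 bond and erode optical purity. The fallback achieves the same bond changes by a Wolff rearrangement, in which only the acyl substituent C4a can migrate. It sets out from 7. C-Trifluoroacetylation at C3 (LiN(SiMe3)2, CF3CO2CH2CF3, THF, −78 °C, kept cold so the enolate does not open the pyranone ring) would give (2S)-6-bromo-2-(3,4-dimethoxyphenyl)-8-methoxy-3-(trifluoroacetyl)chroman-4-one F1. Detrifluoroacetylative diazo transfer (MsN3, Et3N, MeCN, H2O, rt) would give the 3-diazoflavanone F2. Pyrex-filtered photolysis of F2 in MeOH should trigger the Wolff ring contraction, and methanol trapping of the ketene should give the ester as a mixture of 11 and its cis epimer, methyl (2S,3R)-5-bromo-2-(3,4-dimethoxyphenyl)-7-methoxy-2,3-dihydrobenzofuran-3-carboxylate F3. F3 is equilibrated to the more stable trans isomer with catalytic NaOMe in MeOH at 0 °C. The fallback returns to the route at 11.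

Step 4 (conjugate arylation). Facial discrimination in the insertion may be insufficient, the electron-rich boronic acid may protodeboronate, or the flavanone may lose optical purity by reversible retro-oxa-Michael ring opening. The fallback builds the flavanone as a racemate and resolves it. It sets out from 2. Claisen–Schmidt condensation with commercial 3,4-dimethoxybenzaldehyde (KOH, EtOH, rt) would give (E)-1-(5-bromo-2-hydroxy-3-methoxyphenyl)-3-(3,4-dimethoxyphenyl)prop-2-en-1-one F4. Oxa-Michael cyclisation (NaOAc, EtOH, reflux) would give racemic 6-bromo-2-(3,4-dimethoxyphenyl)-8-methoxychroman-4-one F5. Kinetic resolution by asymmetric transfer hydrogenation (Cp*RhCl[TsDPEN], HCO2H/Et3N, EtOAc, 40 °C), with the catalyst antipode chosen so that the (R)-ketone is reduced faster, should convert that enantiomer into (2R,4R)-cis-6-bromo-2-(3,4-dimethoxyphenyl)-8-methoxychroman-4-ol F6. The unreacted (S)-ketone is separated by chromatography. The fallback returns to the route at 7.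

Step 6 (Heck coupling). Oxidative addition into the electron-rich aryl bromide may be slow and force temperatures at which the C3 ester enolises, leading to epimerisation or E1cB opening of the dihydrofuran with loss of C2 integrity. The fallback removes the acidic centre before the cross-coupling and brings in the side chain at its final oxidation level. It sets out from 11. Reduction (i-Bu2AlH, CH2Cl2, −78 °C) would give [(2S,3R)-5-bromo-2-(3,4-dimethoxyphenyl)-7-methoxy-2,3-dihydrobenzofuran-3-yl]methanol F7. Suzuki–Miyaura coupling with commercial (E)-3-(tert-butyldimethylsilyloxy)prop-1-enylboronic acid pinacol ester (PdCl2(dppf), K2CO3, dioxane/H2O, 80 °C) would give the silyl ether of the target, (E)-tert-butyldimethylsilyl-protected Hierochin B F8. Desilylation (Bu4NF, THF, 0 °C) then gives the target directly. The fallback returns to the route at 14 and bypasses 13.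

**Further compounds**

F1 | step 5 | (2S)-6-bromo-2-(3,4-dimethoxyphenyl)-8-methoxy-3-(trifluoroacetyl)chroman-4-one | COc1ccc([C@H]2Oc3c(OC)cc(Br)cc3C(=O)C2C(=O)C(F)(F)F)cc1OC
F2 | step 5 | (2R)-6-bromo-3-diazo-2-(3,4-dimethoxyphenyl)-8-methoxychroman-4-one (same spatial arrangement at C2 as in 7) | COc1ccc([C@H]2Oc3c(OC)cc(Br)cc3C(=O)C2=[N+]=[N-])cc1OC
F3 | step 5 | methyl (2S,3R)-5-bromo-2-(3,4-dimethoxyphenyl)-7-methoxy-2,3-dihydrobenzofuran-3-carboxylate (cis) | COc1ccc([C@H]2Oc3c(OC)cc(Br)cc3[C@H]2C(=O)OC)cc1OC
F4 | step 4 | (E)-1-(5-bromo-2-hydroxy-3-methoxyphenyl)-3-(3,4-dimethoxyphenyl)prop-2-en-1-one | COc1ccc(/C=C/C(=O)c2cc(Br)cc(OC)c2O)cc1OC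
F5 | step 4 | racemic 6-bromo-2-(3,4-dimethoxyphenyl)-8-methoxychroman-4-one | COc1ccc(C2Oc3c(OC)cc(Br)cc3C(=O)C2)cc1OC
F6 | step 4 | (2R,4R)-cis-6-bromo-2-(3,4-dimethoxyphenyl)-8-methoxychroman-4-ol | COc1ccc([C@@H]2Oc3c(OC)cc(Br)cc3[C@H](O)C2)cc1OC
F7 | step 6 | [(2S,3R)-5-bromo-2-(3,4-dimethoxyphenyl)-7-methoxy-2,3-dihydrobenzofuran-3-yl]methanol | COc1ccc([C@H]2Oc3c(OC)cc(Br)cc3[C@@H]2CO)cc1OC
F8 | step 6 | [(2S,3R)-5-[(E)-3-(tert-butyldimethylsilyloxy)prop-1-enyl]-2-(3,4-dimethoxyphenyl)-7-methoxy-2,3-dihydrobenzofuran-3-yl]methanol | COc1ccc([C@H]2Oc3c(OC)cc(/C=C/CO[Si](C)(C)C(C)(C)C)cc3[C@@H]2CO)cc1OC
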